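**Retrosynthetic overview**
1. Target 21 ⇐ 5-O-methyl ether 20; the last step is a chelation-controlled O-demethylation.
2. Ring C of 20 ⇐ seven-membered O,O-acetal 18 by ring contraction: the acetal carbon shifts from oxygen to the neighbouring carbon (1,2-shift), which forms C2–C3 and sets both stereocentres.
3. Acetal 18 ⇐ glycolyl phenol 12 + aldehyde 16.
4. 12 ⇐ resorcinol 1 (O-methylation, C–H borylation/oxidation, two ortho-lithiations with prenyl bromide 6 and Weinreb amide 9); 16 ⇐ 4-bromophenol 13 + DMF.
5. Ring order: rings A and B are bought as benzene rings; the seven-membered acetal ring is closed first and is then contracted to ring C.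

Assumptions: the ligand enantiomer that gives the (2R,3R) series in step 9 is assigned by a test run; Weinreb amide 9 is bought as its silyl ether; acetal 18 is used as the racemate because its stereocentre is erased in step 9.

**Step 1**
Reactants: 1 resorcinol
Product: 2 1,3-dimethoxybenzene
Conditions: MeI, K2CO3, acetone, reflux
Reagents that add atoms: iodomethane, CI
Why: Williamson ether synthesis on both phenols gives the symmetric dimethyl ether, one methyl of which ends as the 7-OMe group.

**Step 2**
Reactants: 2 1,3-dimethoxybenzene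
Product: 4 3,5-dimethoxyphenol, via aryl boronate 3 (not isolated)
Conditions: [Ir(OMe)(cod)]2 (1 mol %), 4,4'-di-tert-butyl-2,2'-bipyridine (2 mol %), B2pin2, cyclohexane, 80 °C; then KHSO5 (as 2KHSO5·KHSO4·K2SO4), acetone/H2O, rt
Reagents that add atoms: bis(pinacolato)diboron, CC1(C)OB(OC1(C)C)B1OC(C)(C)C(C)(C)O1 (boron of 3 only); potassium peroxymonosulfate, [K+].[O-]S(=O)(=O)OO (phenol oxygen)
Why: Iridium-catalysed C–H borylation is sterically controlled and C5 is the only C–H not ortho to a methoxy group, and oxidation of the C–B bond then gives the phenol (one-pot borylation/oxidation).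

**Step 3**
Reactants: 4 3,5-dimethoxyphenol
Product: 5 1,3-dimethoxy-5-(methoxymethoxy)benzene
Conditions: MOMCl, iPr2NEt, CH2Cl2, 0 °C → rt
Reagents that add atoms: chloromethyl methyl ether, COCCl
Why: O-alkylation of the phenol gives the MOM ether, which protects the future ring oxygen O1 and serves as the directing group for both lithiations.

**Step 4**
Reactants: 5 1,3-dimethoxy-5-(methoxymethoxy)benzene; 6 1-bromo-3-methylbut-2-ene (prenyl bromide)
Product: 8 1,5-dimethoxy-3-(methoxymethoxy)-2-(3-methylbut-2-en-1-yl)benzene, via aryllithium 7 (not isolated)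
Conditions: n-BuLi, THF, 0 °C; then CuI (10 mol %), 6, −78 °C → rt
Reagents that add atoms: n-butyllithium, [Li]CCCC (lithium of 7 only)
Why: Directed ortho-metalation takes the C–H between OMOM and OMe (MOM is the stronger director, so lithiation between the two methoxy groups is minor), and copper-catalysed SN2 allylation then places the prenyl group next to the future O1.

**Step 5**
Reactants: 8 1,5-dimethoxy-3-(methoxymethoxy)-2-(3-methylbut-2-en-1-yl)benzene; 9 2-[(tert-butyldimethylsilyl)oxy]-N-methoxy-N-methylacetamide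
Product: 12 2-hydroxy-1-[2-hydroxy-4,6-dimethoxy-3-(3-methylbut-2-en-1-yl)phenyl]ethan-1-one, via aryllithium 10 (not isolated), via protected ketone 11 (not isolated)
Conditions: n-BuLi, THF, 0 °C; then 9, −78 → 0 °C; then 2 M HCl in MeOH, rt
Reagents that add atoms: n-butyllithium, [Li]CCCC (lithium of 10 only)
Why: A second directed ortho-metalation at the remaining position ortho to OMOM followed by Weinreb ketone synthesis gives the aryl ketone without over-addition, and methanolic HCl cleaves the ortho-acyl MOM ether and the primary silyl ether in the same flask.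

**Step 6**
Reactants: 13 4-bromophenol
Product: 14 (4-bromophenoxy)(tert-butyl)dimethylsilane
Conditions: TBSCl, imidazole, DMF, rt
Reagents that add atoms: tert-butyldimethylsilyl chloride, CC(C)(C)[Si](C)(C)Cl
Why: Standard silylation protects the phenol of ring B for the organolithium and Lewis acid steps.

**Step 7**
Reactants: 14 (4-bromophenoxy)(tert-butyl)dimethylsilane
Product: 16 4-[(tert-butyldimethylsilyl)oxy]benzaldehyde, via aryllithium 15 (not isolated)
Conditions: n-BuLi, THF, −78 °C; then DMF, −78 °C → rt; H2O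
Reagents that add atoms: n-butyllithium, [Li]CCCC (lithium of 15 only); N,N-dimethylformamide, CN(C)C=O
Why: Bromine–lithium exchange followed by formylation with DMF (Bouveault aldehyde synthesis) gives the aldehyde whose carbonyl carbon becomes C2.

**Step 8**
Reactants: 12 2-hydroxy-1-[2-hydroxy-4,6-dimethoxy-3-(3-methylbut-2-en-1-yl)phenyl]ethan-1-one; 16 4-[(tert-butyldimethylsilyl)oxy]benzaldehyde
Product: 18 rac-2-[4-[(tert-butyldimethylsilyl)oxy]phenyl]-6,8-dimethoxy-9-(3-methylbut-2-en-1-yl)-4H-1,3-benzodioxepin-5-one, via dimethyl acetal 17 (not isolated)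
Conditions: 16, HC(OMe)3, PPTS (10 mol %), PhMe, rt; then 12, 5 Å MS, 60 °C
Reagents that add atoms: trimethyl orthoformate, COC(OC)OC (methoxy groups of 17 only)
Why: Acid-catalysed transacetalisation of the dimethyl acetal by the phenol and the primary alcohol, driven by removal of methanol, closes the benzo-fused seven-membered acetal; the single acetal stereocentre is formed racemic.

**Step 9**
Reactants: 18 rac-2-[4-[(tert-butyldimethylsilyl)oxy]phenyl]-6,8-dimethoxy-9-(3-methylbut-2-en-1-yl)-4H-1,3-benzodioxepin-5-one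
Product: 20 (2R,3R)-3-hydroxy-2-(4-hydroxyphenyl)-5,7-dimethoxy-8-(3-methylbut-2-en-1-yl)-2,3-dihydro-4H-chromen-4-one, via silyl ether 19 (not isolated)
Conditions: Sc(OTf)3 (10 mol %), iPr-pybox (12 mol %, whichever enantiomer leads to the 2R,3R series), 2,6-di-tert-butyl-4-methylpyridine (20 mol %), 4 Å MS, CH2Cl2, −40 → −20 °C; then KHF2, MeOH, rt
Reagents that add atoms: none
Why: Proposed new method: a stereoconvergent, catalyst-controlled ring contraction of a seven-membered O,O-acetal in which the acetal carbon C2 shifts from O3 to C4 (oxygen-to-carbon 1,2-shift); the chiral trivalent scandium complex chelates the ketone oxygen and O3, which ionises the C2–O3 bond selectively and erases the racemic acetal centre, and proton transfer through the hindered pyridine leaves a scandium enediolate held next to an aryl-stabilised oxocarbenium ion; collapse of this ion pair at carbon through a chair-like transition state closes ring C, sets C3 (R) under catalyst control and C2 (R) trans to it (the trans isomer is also the thermodynamic one, since C2 can re-ionise), and KHF2 then removes the aryl silyl ether in the same flask; the closest known reaction types are the Petasis–Ferrier rearrangement, Lewis-acid-catalysed 1,3 oxygen-to-carbon shifts of acetals and chiral-Lewis-acid direct aldol reactions of alpha-hydroxy ketones.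

**Step 10**
Reactants: 20 (2R,3R)-3-hydroxy-2-(4-hydroxyphenyl)-5,7-dimethoxy-8-(3-methylbut-2-en-1-yl)-2,3-dihydro-4H-chromen-4-one
Product: 21 (2R,3R)-3,5-dihydroxy-2-(4-hydroxyphenyl)-7-methoxy-8-(3-methylbut-2-en-1-yl)-2,3-dihydro-4H-chromen-4-one
Conditions: MgI2·OEt2 (4 equiv), THF, 60 °C; then 1 M aq. HCl
Reagents that add atoms: none
Why: Chelation-assisted ether cleavage (magnesium bound between the C4 carbonyl and the 5-OMe oxygen, SN2 attack of iodide on the methyl group) removes only the 5-O-methyl group and leaves the 7-OMe group, the prenyl alkene and both stereocentres untouched.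

**Compound list**
1 | resorcinol (benzene-1,3-diol) | Oc1cccc(O)c1 | starting material
2 | 1,3-dimethoxybenzene | COc1cccc(OC)c1 | intermediate
3 | 2-(3,5-dimethoxyphenyl)-4,4,5,5-tetramethyl-1,3,2-dioxaborolane | COc1cc(OC)cc(c1)B1OC(C)(C)C(C)(C)O1 | intermediate (not isolated)
4 | 3,5-dimethoxyphenol | COc1cc(O)cc(OC)c1 | intermediate
5 | 1,3-dimethoxy-5-(methoxymethoxy)benzene | COCOc1cc(OC)cc(OC)c1 | intermediate
6 | 1-bromo-3-methylbut-2-ene (prenyl bromide) | CC(C)=CCBr | starting material
7 | [2,4-dimethoxy-6-(methoxymethoxy)phenyl]lithium | [Li]c1c(OCOC)cc(OC)cc1OC | intermediate (not isolated)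
8 | 1,5-dimethoxy-3-(methoxymethoxy)-2-(3-methylbut-2-en-1-yl)benzene | COCOc1cc(OC)cc(OC)c1CC=C(C)C | intermediate
9 | 2-[(tert-butyldimethylsilyl)oxy]-N-methoxy-N-methylacetamide | CON(C)C(=O)CO[Si](C)(C)C(C)(C)C | starting material
10 | [4,6-dimethoxy-2-(methoxymethoxy)-3-(3-methylbut-2-en-1-yl)phenyl]lithium | [Li]c1c(OC)cc(OC)c(CC=C(C)C)c1OCOC | intermediate (not isolated)
11 | 2-[(tert-butyldimethylsilyl)oxy]-1-[4,6-dimethoxy-2-(methoxymethoxy)-3-(3-methylbut-2-en-1-yl)phenyl]ethan-1-one | COCOc1c(CC=C(C)C)c(OC)cc(OC)c1C(=O)CO[Si](C)(C)C(C)(C)C | intermediate (not isolated)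
12 | 2-hydroxy-1-[2-hydroxy-4,6-dimethoxy-3-(3-methylbut-2-en-1-yl)phenyl]ethan-1-one | COc1cc(OC)c(C(=O)CO)c(O)c1CC=C(C)C | intermediate
13 | 4-bromophenol | Oc1ccc(Br)cc1 | starting material
14 | (4-bromophenoxy)(tert-butyl)dimethylsilane | CC(C)(C)[Si](C)(C)Oc1ccc(Br)cc1 | intermediate
15 | [4-[(tert-butyldimethylsilyl)oxy]phenyl]lithium | [Li]c1ccc(O[Si](C)(C)C(C)(C)C)cc1 | intermediate (not isolated)
16 | 4-[(tert-butyldimethylsilyl)oxy]benzaldehyde | O=Cc1ccc(O[Si](C)(C)C(C)(C)C)cc1 | intermediate
17 | tert-butyl[4-(dimethoxymethyl)phenoxy]dimethylsilane | COC(OC)c1ccc(O[Si](C)(C)C(C)(C)C)cc1 | intermediate (not isolated)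
18 | rac-2-[4-[(tert-butyldimethylsilyl)oxy]phenyl]-6,8-dimethoxy-9-(3-methylbut-2-en-1-yl)-4H-1,3-benzodioxepin-5-one | COc1cc(OC)c2c(c1CC=C(C)C)OC(c1ccc(O[Si](C)(C)C(C)(C)C)cc1)OCC2=O | intermediate
19 | (2R,3R)-2-[4-[(tert-butyldimethylsilyl)oxy]phenyl]-3-hydroxy-5,7-dimethoxy-8-(3-methylbut-2-en-1-yl)-2,3-dihydro-4H-chromen-4-one | COc1cc(OC)c2c(c1CC=C(C)C)O[C@H](c1ccc(O[Si](C)(C)C(C)(C)C)cc1)[C@@H](O)C2=O | intermediate (not isolated)
20 | (2R,3R)-3-hydroxy-2-(4-hydroxyphenyl)-5,7-dimethoxy-8-(3-methylbut-2-en-1-yl)-2,3-dihydro-4H-chromen-4-one | COc1cc(OC)c2c(c1CC=C(C)C)O[C@H](c1ccc(O)cc1)[C@@H](O)C2=O | intermediate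
21 | (2R,3R)-3,5-dihydroxy-2-(4-hydroxyphenyl)-7-methoxy-8-(3-methylbut-2-en-1-yl)-2,3-dihydro-4H-chromen-4-one | COc1cc(O)c2c(c1CC=C(C)C)O[C@H](c1ccc(O)cc1)[C@@H](O)C2=O | target

**Step count and risks**
Total steps: 10. Longest linear sequence: 8 (steps 1–5 and 8–10, from resorcinol).

Step 9 (proposed new ring contraction). The reaction is unprecedented: the oxocarbenium ion could be trapped by the prenyl alkene (Prins-type), the product can bind the catalyst, and the enantioselectivity is untested. Fallback, known chemistry: set out from 12 and 16. A syn-selective direct aldol reaction with Et2Zn and ProPhenol (dinuclear zinc catalyst, enantiomer chosen for the 2R,3S diol, one extra equivalent of Et2Zn for the free phenol, THF, 4 Å MS, −20 °C) gives the syn diol (2R,3S)-3-[4-[(tert-butyldimethylsilyl)oxy]phenyl]-2,3-dihydroxy-1-[2-hydroxy-4,6-dimethoxy-3-(3-methylbut-2-en-1-yl)phenyl]propan-1-one F1. Intramolecular Mitsunobu etherification (PPh3, DIAD, THF, 0 °C) then closes ring C through the phenol with inversion at the benzylic carbon. This comes back to the route at 19, which is desilylated with KHF2 in MeOH as in step 9 to give 20.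

Step 8 (seven-membered acetal). The phenol is hindered and hydrogen-bonded to the ketone, mixed aryl alkyl acetals are labile, and acid next to the prenyl group can lead to side reactions. Fallback: set out from 12 and silylate both hydroxyl groups (TMSCl, Et3N, CH2Cl2) to the bis(trimethylsilyl) ether 1-[4,6-dimethoxy-3-(3-methylbut-2-en-1-yl)-2-[(trimethylsilyl)oxy]phenyl]-2-[(trimethylsilyl)oxy]ethan-1-one F2. A Noyori acetalisation with 16 (TMSOTf, 5 mol %, CH2Cl2, −78 °C) then forms the acetal under kinetic, aprotic conditions and comes back to the route at 18.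

Step 5 (second ortho-lithiation and acylation). n-BuLi may deprotonate the allylic-benzylic CH2 of the prenyl group or the position between the two methoxy groups. Fallback: set out from 8 and remove the MOM group (HCl, MeOH, rt) to give 3,5-dimethoxy-2-(3-methylbut-2-en-1-yl)phenol F3. Ortho-selective formylation (MgCl2, Et3N, paraformaldehyde, MeCN, reflux) at the only free ortho position gives 2-hydroxy-4,6-dimethoxy-3-(3-methylbut-2-en-1-yl)benzaldehyde F4. An NHC-catalysed hydroxymethylation with paraformaldehyde (thiazolium salt, iPr2NEt, THF, 60 °C) then converts the aldehyde into the glycolyl ketone and comes back to the route at 12.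

**Further compounds**
F1 | step 9 | (2R,3S)-3-[4-[(tert-butyldimethylsilyl)oxy]phenyl]-2,3-dihydroxy-1-[2-hydroxy-4,6-dimethoxy-3-(3-methylbut-2-en-1-yl)phenyl]propan-1-one | COc1cc(OC)c(C(=O)[C@H](O)[C@@H](O)c2ccc(O[Si](C)(C)C(C)(C)C)cc2)c(O)c1CC=C(C)C
F2 | step 8 | 1-[4,6-dimethoxy-3-(3-methylbut-2-en-1-yl)-2-[(trimethylsilyl)oxy]phenyl]-2-[(trimethylsilyl)oxy]ethan-1-one | COc1cc(OC)c(C(=O)CO[Si](C)(C)C)c(O[Si](C)(C)C)c1CC=C(C)C
F3 | step 5 | 3,5-dimethoxy-2-(3-methylbut-2-en-1-yl)phenol | COc1cc(O)c(CC=C(C)C)c(OC)c1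
F4 | step 5 | 2-hydroxy-4,6-dimethoxy-3-(3-methylbut-2-en-1-yl)benzaldehyde | COc1cc(OC)c(C=O)c(O)c1CC=C(C)C
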